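Numbering used throughout: ring A is C1–C6 (C1 bears OH, C2 and C4 bear Br, C6 bears the ether oxygen); ring B is C1'–C6' (C1' bears the ether oxygen, C3', C4' and C5' bear Br, C6' bears OH).

Assumption: tert-butyl 2-chloroacetoacetate (6) is made in one step rather than bought, and every sp3 stereocentre on the way is racemic and is erased before the end.

## The problem

Compound 16 is a diaryl ether of two ortho-hydroxyphenyl rings that carry five bromines. It has no stereocentre, so the task is one of regiochemistry. Ring A is the easy half: its bromines at C2 and C4 are ortho and para to the C1 hydroxyl and follow from ordinary bromination of a phenol. Ring B is the hard half: C3' and C5' are para and ortho to the C6' hydroxyl, but the C4' bromine is meta to it. Only the weaker ether oxygen could direct a bromine to C4', so electrophilic substitution cannot be trusted to place it. The ether bond joins two ortho-oxygenated, heavily brominated rings, so an aryl C–O coupling would meet steric hindrance and competing C–Br sites. The aryl C–Br bonds rule out hydrogenolysis, zerovalent metal catalysis and halogen–metal exchange conditions, and free phenols are easily oxidised or over-brominated, so one hydroxyl stays masked until the end. The enabling feature is that C6'–O and C4'–Br stand in a 1,3-relationship, which is the pattern of the two carbonyls of a cyclohexane-1,3-dione. C1', next to C6', carries the ether oxygen and so corresponds to the α-carbon of an acetoacetate, where a C–O bond can be made by substitution at sp3 carbon. The only stereocentre that appears is the transient, racemic quaternary C1'; it controls regiochemistry (it tells the two carbonyls apart) and disappears on aromatisation.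

## Retrosynthesis

**16 from 15.** The O–CH3 bond on ring A is cut last. A methyl ether is chosen because it must survive tert-butoxide, trifluoroacetic acid and bromine. It also keeps ring A less activated than a phenol while ring B is brominated. The forward step asks only for clean BBr3 demethylation beside a diaryl ether.

**15 from 13.** The C3'–Br and C5'–Br bonds are cut and ring B is taken back to the cyclohexenone level. In 13 the C4' bromine is already fixed as a vinyl bromide. The forward reaction must oxidise the enone to the phenol 14 and then brominate ortho and para to the new C6' hydroxyl, which are exactly the positions still needed. Placing these two bromines earlier is impossible on a saturated ring and unnecessary on an aromatic one.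

**13 from 11 and 10.** The C1' carboxyl group is restored and the C4'–Br bond is traced back to the C4' carbonyl of dione 10. Bromoenone formation is placed before loss of the ester, because only the quaternary C1' makes the C6' carbonyl clearly more hindered than C4'. The ester is tert-butyl so that it leaves under anhydrous acid (11 to 13 through acid 12). A halide-mediated dealkoxycarbonylation at high temperature would threaten the vinylogous acyl bromide by exchange or hydrolysis.

**10 from 7 and 8.** The C1'–C2' and C4'–C5' bonds are cut. This reduces the six-membered ring to the aryloxyacetoacetate 7 and ethyl acrylate 8, joined through the open-chain adduct 9. The cut is preferred over any aryl–aryl ether coupling because it builds the ring whose substitution pattern cannot be reached by substitution chemistry. The forward reaction needs Michael addition of a hindered stabilised enolate and then ring closure by the methyl ketone enolate faster than loss of the acetyl group.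

**7 from 4 and 6.** The C1'–O bond is cut at sp3 carbon to give phenol 4 and chloride 6. An SN2 alkylation with a doubly activated chloride replaces a copper-mediated coupling between two polybrominated arenes. The forward step asks only for O-alkylation of a moderately hindered phenoxide.

**6 from 5.** The C–Cl bond is cut to give tert-butyl acetoacetate 5, a bulk chemical; the forward step is monochlorination.

**4 from 3, 2 and 1.** The ring A bromines are traced back to bromination of 1, whose free hydroxyl directs to C2 and C4 while the benzyl ether holds the position of the future ether oxygen. Methylation (2 to 3) and debenzylation (3 to 4) then exchange the roles of the two oxygens. Bromination of a simple 2-alkoxyphenol with the opposite oxygen free would give the wrong isomer, so the exchange is needed.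

## Roads not taken

**Alternative 1:** The cut removes the four C–Br bonds at C2, C4, C3' and C5' in one stroke and replaces the C4' bromine by an amino group. In the forward direction 5-amino-2-(2-hydroxyphenoxy)phenol A1 is brominated four times to 3-amino-2,4-dibromo-6-(3,5-dibromo-2-hydroxyphenoxy)phenol A2, and a Sandmeyer reaction (diazotisation, CuBr) then gives 16.

- Merits: all directing effects agree. The ring A hydroxyl sends bromine to C2 and C4. The C4' amine sends it to C3' and C5', which are also para and ortho to the C6' hydroxyl. Nitrogen marks the one position that substitution cannot reach. A1 should be reachable by SNAr on a nitro-activated aryl fluoride, reduction and demethylation, so this road is roughly half as long as the chosen one and is clearly better in step count.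
- Weak points: A1 is an extremely electron-rich aminobisphenol and bromine is an oxidant, so N-bromination, quinone imine formation and ipso attack threaten the fourfold bromination. The Sandmeyer step must diazotise a weakly basic amine flanked by two bromines in the presence of two free phenols, and reduction instead of bromination of the aryl radical would give a tetrabromide that is hard to separate.
- Comparison: the chosen plan is longer. In return, no step depends on handling an oxidation-prone aminophenol or a diazonium salt, and the position of every substituent follows from the connectivity of open-chain precursors.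

**Alternative 2:** The cut opens ring A at C1–C2 and C5–C6. A Diels–Alder reaction of 3,5-dibromo-2H-pyran-2-one A3 with the ketene acetal 1,1-bis(trimethylsilyloxy)-2-(3,4,5-tribromo-2-methoxyphenoxy)ethene A4 across C3 and C6 of the pyrone is followed by loss of CO2 and Me3SiOH. This gives [2,4-dibromo-6-(3,4,5-tribromo-2-methoxyphenoxy)phenoxy]trimethylsilane A5, and desilylation and demethylation lead to 16.

- Merits: it is convergent. The pyrone bromines arrive at C2 and C4 by construction, and the ether oxygen comes in on the dienophile, so no aryl C–O coupling is needed. As a way of making the diaryl ether it is at least as elegant as the chosen alkylation.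
- Weak points: the ring construction is spent on ring A, which plain bromination can make. The difficult ring B pattern must already be present in 3,4,5-tribromo-2-methoxyphenol A6, the source of A4, and making A6 meets the same meta-bromine problem. A4 is a hydrolytically fragile bis-silyl ketene acetal.
- Comparison: the alternative moves the difficulty rather than solving it. The chosen plan builds the ring that substitution chemistry cannot deliver.

**Alternative 3:** The cut traces both hydroxyls (C1–O and C6'–O) to formyl groups. Peracid oxidation of 2,3,4-tribromo-6-(3,5-dibromo-2-formylphenoxy)benzaldehyde A7 would give, by twofold aryl migration, 2,4-dibromo-6-(3,4,5-tribromo-2-formyloxyphenoxy)phenyl formate A8, and hydrolysis would give 16.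

- Merits: the formyl groups would activate ortho fluorides for a copper-free SNAr assembly of A7, and the end game is short and mild.
- Weak points: aryl migration in the Dakin and Baeyer–Villiger manifold needs an electron-rich migrating ring. Both rings of A7 are bromine-laden and each formyl group has two ortho neighbours, so hydride migration to carboxylic acids should compete strongly, and it must be suppressed twice. The ring B half of A7 still needs the contiguous tribromo pattern, to be made by metalation of a polybromoarene with its risk of halogen migration.
- Comparison: the end game is shorter, but the key step is electronically mismatched. The chosen key step is matched: a stabilised enolate adds to an acrylate and an acidic dione is the thermodynamic sink.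

Key step: step 6

## Route

Step 1
Reactants: 1 2-(benzyloxy)phenol
Product: 2 2-(benzyloxy)-4,6-dibromophenol
Conditions: NBS (2.1 equiv), MeCN, 0 °C to rt
Reagents that add atoms: N-bromosuccinimide, O=C1CCC(=O)N1Br
Why: Electrophilic aromatic bromination; the free hydroxyl is the strongest donor and directs bromine to its para and its one free ortho position (the future C4 and C2), while the benzyloxy group occupies the other ortho site.

Step 2
Reactants: 2 2-(benzyloxy)-4,6-dibromophenol
Product: 3 1-(benzyloxy)-3,5-dibromo-2-methoxybenzene
Conditions: MeI, K2CO3, DMF, rt
Reagents that add atoms: iodomethane, CI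
Why: Williamson etherification of an acidic dibromophenol; the methyl ether is chosen to survive base, acid and bromine until the last step.

Step 3
Reactants: 3 1-(benzyloxy)-3,5-dibromo-2-methoxybenzene
Product: 4 3,5-dibromo-2-methoxyphenol
Conditions: BCl3 (2 equiv), C6HMe5 (3 equiv), CH2Cl2, −78 °C; then H2O
Reagents that add atoms: none
Why: Lewis acid debenzylation with a cation scavenger; at −78 °C the benzyl ether ionises far more readily than the methyl ether and pentamethylbenzene traps the benzyl cation, so the methyl ether and the aryl bromides (which hydrogenolysis would endanger) remain.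

Step 4
Reactants: 5 tert-butyl 3-oxobutanoate
Product: 6 tert-butyl 2-chloro-3-oxobutanoate (racemic)
Conditions: SO2Cl2 (1.0 equiv), CH2Cl2, 0 °C to rt
Reagents that add atoms: sulfuryl chloride, O=S(=O)(Cl)Cl
Why: α-Chlorination of a β-keto ester through its enol; one equivalent at low temperature stops at the monochloride and the escaping gases spare the tert-butyl ester.

Step 5
Reactants: 4 3,5-dibromo-2-methoxyphenol; 6 tert-butyl 2-chloro-3-oxobutanoate (racemic)
Product: 7 tert-butyl 2-(3,5-dibromo-2-methoxyphenoxy)-3-oxobutanoate (racemic)
Conditions: K2CO3, acetone, reflux
Reagents that add atoms: none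
Why: SN2 O-alkylation of a phenoxide by a doubly activated secondary chloride, the standard entry to 2-aryloxyacetoacetates; the C1'–O bond is made at sp3 carbon, so no aryl C–Br bond is put at risk.

Step 6
Reactants: 7 tert-butyl 2-(3,5-dibromo-2-methoxyphenoxy)-3-oxobutanoate (racemic); 8 ethyl acrylate
Product: 10 tert-butyl 1-(3,5-dibromo-2-methoxyphenoxy)-2,4-dioxocyclohexane-1-carboxylate (racemic), via Michael adduct 9 (not isolated)
Conditions: KOtBu (2.0 equiv), THF, 0 °C to rt; then 1 M HCl
Reagents that add atoms: none
Why: Consecutive Michael addition and Claisen (Dieckmann-type) cyclisation, the known route from methyl ketones and acrylates to cyclohexane-1,3-diones. KOtBu deprotonates 7 between its two carbonyls and this enolate adds through C1' to the β-carbon of 8, forming C1'–C2' and giving 9. Proton transfer then generates the methyl ketone enolate of 9, whose C5' attacks the ethyl ester carbonyl C4' in a 6-(enolexo)-exo-trig acyl substitution that expels ethoxide and closes ring B. Deprotonation of the acidic 1,3-dione makes the closure irreversible, so about one equivalent of base is consumed and the dione is released on acidification. C1' becomes quaternary but is formed from a planar enolate with no chiral influence, so 10 is racemic; this is harmless because the centre is erased in step 9. The step needs ring closure to outrun retro-Claisen loss of the acetyl group and retro-Michael reaction. The hindered, non-nucleophilic tert-butoxide and the thermodynamic sink of the dione enolate secure this. The tert-butyl ester cannot interfere, since it is hindered and attack on it by either enolate would form a four-membered ring.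

Step 7
Reactants: 10 tert-butyl 1-(3,5-dibromo-2-methoxyphenoxy)-2,4-dioxocyclohexane-1-carboxylate (racemic)
Product: 11 tert-butyl 4-bromo-1-(3,5-dibromo-2-methoxyphenoxy)-2-oxocyclohex-3-ene-1-carboxylate (racemic)
Conditions: Ph3PBr2 (1.2 equiv), Et3N (1.3 equiv), CH2Cl2, 0 °C to rt
Reagents that add atoms: triphenylphosphine dibromide, BrP(Br)(c1ccccc1)(c1ccccc1)c1ccccc1
Why: β-Bromoenone formation from a 1,3-dione (vinylogous acid to vinylogous acyl bromide); the enolate oxygen remote from the quaternary C1' is activated as its oxyphosphonium salt and bromide adds and eliminates at the unhindered C4', as known for 4,4-disubstituted cyclohexane-1,3-diones. The basic medium spares the tert-butyl ester.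

Step 8
Reactants: 11 tert-butyl 4-bromo-1-(3,5-dibromo-2-methoxyphenoxy)-2-oxocyclohex-3-ene-1-carboxylate (racemic)
Product: 13 3-bromo-6-(3,5-dibromo-2-methoxyphenoxy)cyclohex-2-en-1-one (racemic), via β-keto acid 12 (not isolated)
Conditions: TFA, CH2Cl2, rt; then toluene, 80 °C
Reagents that add atoms: none
Why: Acidolysis of the tert-butyl ester followed by thermal decarboxylation of the β-keto acid through its cyclic six-membered transition state; the dienol so formed is protonated at C1' to give the conjugated bromoenone. No nucleophilic halide or water is present that could exchange or hydrolyse the vinyl bromide.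

Step 9
Reactants: 13 3-bromo-6-(3,5-dibromo-2-methoxyphenoxy)cyclohex-2-en-1-one (racemic)
Product: 15 2,3,4-tribromo-6-(3,5-dibromo-2-methoxyphenoxy)phenol, via bromophenol 14 (not isolated)
Conditions: Br2 (3.0 equiv), AcOH, rt to 60 °C
Reagents that add atoms: bromine, BrBr
Why: Bromination–dehydrobromination aromatisation of a cyclohexenone followed by electrophilic bromination of the phenol formed: bromination next to the carbonyl at C1' (or at the γ-carbon C3') and loss of HBr lead to the phenol tautomer 14. Its new C6' hydroxyl directs two further bromines to C3' (para) and C5' (ortho), whereas C2' (meta to OH) and the dibrominated anisole ring A are much less reactive.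

Step 10
Reactants: 15 2,3,4-tribromo-6-(3,5-dibromo-2-methoxyphenoxy)phenol
Product: 16 2,3,4-tribromo-6-(3,5-dibromo-2-hydroxyphenoxy)phenol
Conditions: BBr3 (3 equiv), CH2Cl2, −78 °C to rt; then H2O
Reagents that add atoms: none
Why: Lewis acid cleavage of an aryl methyl ether with BBr3; the diaryl ether and the aryl bromides are inert and the free phenol only consumes one further equivalent of reagent.

## Compound list

1 | 2-(benzyloxy)phenol | Oc1ccccc1OCc1ccccc1 | starting material
2 | 2-(benzyloxy)-4,6-dibromophenol | Oc1c(Br)cc(Br)cc1OCc1ccccc1 | intermediate
3 | 1-(benzyloxy)-3,5-dibromo-2-methoxybenzene | COc1c(Br)cc(Br)cc1OCc1ccccc1 | intermediate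
4 | 3,5-dibromo-2-methoxyphenol | COc1c(Br)cc(Br)cc1O | intermediate
5 | tert-butyl 3-oxobutanoate | CC(=O)CC(=O)OC(C)(C)C | starting material
6 | tert-butyl 2-chloro-3-oxobutanoate (racemic) | CC(=O)C(Cl)C(=O)OC(C)(C)C | intermediate
7 | tert-butyl 2-(3,5-dibromo-2-methoxyphenoxy)-3-oxobutanoate (racemic) | CC(=O)C(Oc1cc(Br)cc(Br)c1OC)C(=O)OC(C)(C)C | intermediate
8 | ethyl acrylate | C=CC(=O)OCC | starting material
9 | 1-tert-butyl 5-ethyl 2-acetyl-2-(3,5-dibromo-2-methoxyphenoxy)pentanedioate (racemic) | CCOC(=O)CCC(Oc1cc(Br)cc(Br)c1OC)(C(C)=O)C(=O)OC(C)(C)C | intermediate (not isolated)
10 | tert-butyl 1-(3,5-dibromo-2-methoxyphenoxy)-2,4-dioxocyclohexane-1-carboxylate (racemic) | CC(C)(C)OC(=O)C1(Oc2cc(Br)cc(Br)c2OC)CCC(=O)CC1=O | intermediate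
11 | tert-butyl 4-bromo-1-(3,5-dibromo-2-methoxyphenoxy)-2-oxocyclohex-3-ene-1-carboxylate (racemic) | CC(C)(C)OC(=O)C1(Oc2cc(Br)cc(Br)c2OC)CCC(Br)=CC1=O | intermediate
12 | 4-bromo-1-(3,5-dibromo-2-methoxyphenoxy)-2-oxocyclohex-3-ene-1-carboxylic acid (racemic) | OC(=O)C1(Oc2cc(Br)cc(Br)c2OC)CCC(Br)=CC1=O | intermediate (not isolated)
13 | 3-bromo-6-(3,5-dibromo-2-methoxyphenoxy)cyclohex-2-en-1-one (racemic) | O=C1C=C(Br)CCC1Oc1cc(Br)cc(Br)c1OC | intermediate
14 | 5-bromo-2-(3,5-dibromo-2-methoxyphenoxy)phenol | Oc1cc(Br)ccc1Oc1cc(Br)cc(Br)c1OC | intermediate (not isolated)
15 | 2,3,4-tribromo-6-(3,5-dibromo-2-methoxyphenoxy)phenol | Oc1c(Br)c(Br)c(Br)cc1Oc1cc(Br)cc(Br)c1OC | intermediate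
16 | 2,3,4-tribromo-6-(3,5-dibromo-2-hydroxyphenoxy)phenol | Oc1c(Br)cc(Br)cc1Oc1cc(Br)c(Br)c(Br)c1O | target

## Step count and risks

Total step count: 10. Longest linear sequence: 9 steps (1 to 16 through steps 1–3 and 5–10); step 4 is a one-step side branch from 5.

**Step 6 (key step).** The most likely failure is cleavage of the acetyl group of 9 by the ethoxide set free in the ring closure, or reversal of the Michael addition, before the methyl ketone enolate closes the ring; the crowded quaternary centre slows the wanted closure. The fallback sets out from 7 and comes back at 10. It forms the same two bonds without any alkoxide.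
- Conjugate addition of 7 to acrolein with catalytic Et3N should give the aldehyde tert-butyl 2-acetyl-2-(3,5-dibromo-2-methoxyphenoxy)-5-oxopentanoate F1.
- An amine-catalysed 6-enolexo aldol addition (L-proline, DMSO) of the methyl ketone to the aldehyde should give the β-hydroxy ketone tert-butyl 1-(3,5-dibromo-2-methoxyphenoxy)-4-hydroxy-2-oxocyclohexane-1-carboxylate F2.
- F2 is oxidised without delay with Dess–Martin periodinane to 10.

**Step 9.** The one-pot sequence may stall at bromoketone intermediates, add bromine across the enone, or run on to bromination at C2' or on ring A, because three different events must occur in order with one reagent. The fallback sets out from 13 and comes back at 15. It separates dehydrogenation from bromination.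
- Kinetic deprotonation at C1' (LDA, THF, −78 °C) and trapping with PhSeBr should give 3-bromo-6-(3,5-dibromo-2-methoxyphenoxy)-6-(phenylselanyl)cyclohex-2-en-1-one F3.
- Oxidation with H2O2 should give the selenoxide 3-bromo-6-(3,5-dibromo-2-methoxyphenoxy)-6-(phenylseleninyl)cyclohex-2-en-1-one F4. Its syn-elimination can only go toward C2', and tautomerisation then gives phenol 14, here isolated.
- 14 is brominated with two equivalents of Br2 in AcOH to 15.

**Step 7.** Bromide may be delivered in part to C6', or the hindered oxyphosphonium intermediate may turn over incompletely. The fallback sets out from 10 and comes back at 11. It separates activation of the oxygen from delivery of the halide.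
- MsCl and K2CO3 should sulfonylate the less hindered enolate oxygen to give tert-butyl 1-(3,5-dibromo-2-methoxyphenoxy)-4-(methanesulfonyloxy)-2-oxocyclohex-3-ene-1-carboxylate F5, which can be purified and its regiochemistry checked.
- Addition–elimination with LiBr in warm acetone then gives 11.

**Step 8.** Solvolysis of the vinyl bromide during the acid treatment and heating, or acid-promoted cyclodehydration of the aryloxy ketone onto ring A, may erode the material. The fallback sets out from 10 and comes back at 13. It removes the ester before the vinyl bromide exists.
- TFA should cleave 10 to 1-(3,5-dibromo-2-methoxyphenoxy)-2,4-dioxocyclohexane-1-carboxylic acid F6, which on warming loses CO2 to give 4-(3,5-dibromo-2-methoxyphenoxy)cyclohexane-1,3-dione F7.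
- Ph3PBr2 and Et3N then give 13, to be separated from its regioisomer. The price is weaker regiocontrol, since C1' is then only tertiary.

## Further compounds

F1 | step 6 | tert-butyl 2-acetyl-2-(3,5-dibromo-2-methoxyphenoxy)-5-oxopentanoate (racemic) | CC(=O)C(CCC=O)(Oc1cc(Br)cc(Br)c1OC)C(=O)OC(C)(C)C
F2 | step 6 | tert-butyl 1-(3,5-dibromo-2-methoxyphenoxy)-4-hydroxy-2-oxocyclohexane-1-carboxylate (racemic, mixture of diastereomers) | CC(C)(C)OC(=O)C1(Oc2cc(Br)cc(Br)c2OC)CCC(O)CC1=O
F3 | step 9 | 3-bromo-6-(3,5-dibromo-2-methoxyphenoxy)-6-(phenylselanyl)cyclohex-2-en-1-one (racemic) | O=C1C=C(Br)CCC1(Oc1cc(Br)cc(Br)c1OC)[Se]c1ccccc1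
F4 | step 9 | 3-bromo-6-(3,5-dibromo-2-methoxyphenoxy)-6-(phenylseleninyl)cyclohex-2-en-1-one (racemic, mixture of diastereomers) | O=C1C=C(Br)CCC1(Oc1cc(Br)cc(Br)c1OC)[Se](=O)c1ccccc1
F5 | step 7 | tert-butyl 1-(3,5-dibromo-2-methoxyphenoxy)-4-(methanesulfonyloxy)-2-oxocyclohex-3-ene-1-carboxylate (racemic) | CC(C)(C)OC(=O)C1(Oc2cc(Br)cc(Br)c2OC)CCC(OS(C)(=O)=O)=CC1=O
F6 | step 8 | 1-(3,5-dibromo-2-methoxyphenoxy)-2,4-dioxocyclohexane-1-carboxylic acid (racemic) | OC(=O)C1(Oc2cc(Br)cc(Br)c2OC)CCC(=O)CC1=O
F7 | step 8 | 4-(3,5-dibromo-2-methoxyphenoxy)cyclohexane-1,3-dione (racemic) | O=C1CCC(Oc2cc(Br)cc(Br)c2OC)C(=O)C1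
A1 | alternative 1 | 5-amino-2-(2-hydroxyphenoxy)phenol | Nc1ccc(Oc2ccccc2O)c(O)c1
A2 | alternative 1 | 3-amino-2,4-dibromo-6-(3,5-dibromo-2-hydroxyphenoxy)phenol | Nc1c(Br)cc(Oc2cc(Br)cc(Br)c2O)c(O)c1Br
A3 | alternative 2 | 3,5-dibromo-2H-pyran-2-one | O=c1occ(Br)cc1Br
A4 | alternative 2 | 1,1-bis(trimethylsilyloxy)-2-(3,4,5-tribromo-2-methoxyphenoxy)ethene | COc1c(OC=C(O[Si](C)(C)C)O[Si](C)(C)C)cc(Br)c(Br)c1Br
A5 | alternative 2 | [2,4-dibromo-6-(3,4,5-tribromo-2-methoxyphenoxy)phenoxy]trimethylsilane | COc1c(Oc2cc(Br)cc(Br)c2O[Si](C)(C)C)cc(Br)c(Br)c1Br
A6 | alternative 2 | 3,4,5-tribromo-2-methoxyphenol | COc1c(O)cc(Br)c(Br)c1Br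
A7 | alternative 3 | 2,3,4-tribromo-6-(3,5-dibromo-2-formylphenoxy)benzaldehyde | O=Cc1c(Br)cc(Br)cc1Oc1cc(Br)c(Br)c(Br)c1C=O
A8 | alternative 3 | 2,4-dibromo-6-(3,4,5-tribromo-2-formyloxyphenoxy)phenyl formate | O=COc1c(Br)cc(Br)cc1Oc1cc(Br)c(Br)c(Br)c1OC=O
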